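**Plan**

- Retrosynthesis: the flavanone is opened at O1–C2 (oxa-Michael) and C2–C3 (Knoevenagel) to a ring A β-keto ester and a biaryl flavone aldehyde. The flavone pyranone is cut at O1–C8a, C4–C4a and O1–C2 to a 3-alkoxyaryne and an arylpropiolic acid. The C6–C3′ biaryl bond is cut last (Suzuki–Miyaura).
- Forward: the biaryl is joined first. Its resorcinol ring is converted by C–H borylation/oxidation, bromination and O→C silyl migration into an ortho-silylaryl triflate. The aryne step then builds the flavone pyranone, and the flavanone pyranone is closed last.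
- Enabling feature: the flavone pyranone shares C4a and C8a with ring A, and the oxygen on C5 is the neighbour of C4a. An aryne spanning C4a–C8a is therefore biased so that a carboxylate oxygen enters at C8a and the acyl carbon ends up on C4a.
- Stereochemistry: the only stereocentre, C2 of the flavanone (S), is set by a cinchona thiourea-catalysed oxa-Michael closure of an alkylidene activated by a tert-butyl ester on the α-carbon. That ester leaves together with the MOM groups in the final acid step.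

Key step: step 11

Assumption: the thiourea derived from 9-amino-9-deoxy-epi-quinidine is taken to give the (2S) series in step 16; if the sense of induction is the opposite, the pseudoenantiomeric quinine-derived thiourea takes its place.

**Route**

Step 1
Reactants: 1 2-bromobenzene-1,3-diol (2-bromoresorcinol)
Product: 2 2-bromo-1,3-bis(methoxymethoxy)benzene
Conditions: MOMCl (2.5 equiv), i-Pr2NEt (3 equiv), CH2Cl2, 0 °C → rt
Reagents that add atoms: chloromethyl methyl ether, COCCl
Why: O-alkylation of both phenols (Williamson-type acetal formation) should give a bis-MOM ether that tolerates the later palladium, organolithium and fluoride steps and that later directs the aryne regiochemistry.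

Step 2
Reactants: 3 3-bromo-4-hydroxybenzaldehyde
Product: 4 3-bromo-4-(methoxymethoxy)benzaldehyde
Conditions: MOMCl (1.3 equiv), i-Pr2NEt (1.6 equiv), CH2Cl2, 0 °C → rt
Reagents that add atoms: chloromethyl methyl ether, COCCl
Why: The acidic para-formyl phenol should be O-alkylated cleanly under amine base (phenol MOM protection).

Step 3
Reactants: 4 3-bromo-4-(methoxymethoxy)benzaldehyde
Product: 5 2-[3-bromo-4-(methoxymethoxy)phenyl]-1,3-dioxolane
Conditions: Me3SiOCH2CH2OSiMe3 (1.5 equiv), Me3SiOTf (5 mol%), CH2Cl2, −78 → −20 °C; pyridine quench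
Reagents that add atoms: 1,2-bis(trimethylsilyloxy)ethane, C[Si](C)(C)OCCO[Si](C)(C)C
Why: Silyl triflate-catalysed acetalisation with the bis-silyl ether of ethylene glycol runs under aprotic, cold conditions, so the aldehyde should be masked without exchange of the aryl MOM ether.

Step 4
Reactants: 5 2-[3-bromo-4-(methoxymethoxy)phenyl]-1,3-dioxolane
Product: 6 2-[5-(1,3-dioxolan-2-yl)-2-(methoxymethoxy)phenyl]-4,4,5,5-tetramethyl-1,3,2-dioxaborolane
Conditions: B2pin2 (1.2 equiv), Pd(dppf)Cl2 (3 mol%), KOAc (3 equiv), 1,4-dioxane, 90 °C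
Reagents that add atoms: bis(pinacolato)diboron, CC1(C)OB(OC1(C)C)B1OC(C)(C)C(C)(C)O1
Why: Miyaura borylation of an aryl bromide is tolerant of acetals and should give the boronate under weakly basic conditions.

Step 5
Reactants: 2 2-bromo-1,3-bis(methoxymethoxy)benzene; 6 2-[5-(1,3-dioxolan-2-yl)-2-(methoxymethoxy)phenyl]-4,4,5,5-tetramethyl-1,3,2-dioxaborolane
Product: 7 2-[3-[2,6-bis(methoxymethoxy)phenyl]-4-(methoxymethoxy)phenyl]-1,3-dioxolane
Conditions: Pd(OAc)2 (3 mol%), SPhos (6 mol%), K3PO4 (3 equiv), toluene/H2O (10:1), 100 °C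
Reagents that add atoms: none
Why: Suzuki–Miyaura coupling with a bulky electron-rich biarylphosphine should handle oxidative addition into the hindered 2,6-dialkoxy bromide and formation of the tri-ortho-substituted biaryl.

Step 6
Reactants: 7 2-[3-[2,6-bis(methoxymethoxy)phenyl]-4-(methoxymethoxy)phenyl]-1,3-dioxolane
Product: 9 4-[5-(1,3-dioxolan-2-yl)-2-(methoxymethoxy)phenyl]-3,5-bis(methoxymethoxy)phenol, via arylboronate 8 (not isolated)
Conditions: [Ir(OMe)(cod)]2 (1.5 mol%), 4,4′-di-tert-butyl-2,2′-bipyridine (3 mol%), B2pin2 (1.0 equiv), THF, 80 °C; then H2O2 (30% aq), NaOH (2 M aq), THF, 0 °C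
Reagents that add atoms: hydrogen peroxide, OO
Why: Sterically governed iridium-catalysed C–H borylation should select the only ring C–H without an ortho substituent (para to the biaryl bond, meta to both MOM ethers), and basic peroxide oxidation of the C–B bond gives the phenol without touching the acetals.

Step 7
Reactants: 9 4-[5-(1,3-dioxolan-2-yl)-2-(methoxymethoxy)phenyl]-3,5-bis(methoxymethoxy)phenol
Product: 10 2-bromo-4-[5-(1,3-dioxolan-2-yl)-2-(methoxymethoxy)phenyl]-3,5-bis(methoxymethoxy)phenol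
Conditions: NBS (1.0 equiv), CH2Cl2, −78 → −30 °C
Reagents that add atoms: N-bromosuccinimide, O=C1CCC(=O)N1Br
Why: Electrophilic bromination of the phloroglucinol-type ring can only occur ortho to the free hydroxyl (para is blocked by the aryl group), and the two ortho sites are equivalent, so one equivalent at low temperature should give a single monobromide.

Step 8
Reactants: 10 2-bromo-4-[5-(1,3-dioxolan-2-yl)-2-(methoxymethoxy)phenyl]-3,5-bis(methoxymethoxy)phenol
Product: 13 4-[5-(1,3-dioxolan-2-yl)-2-(methoxymethoxy)phenyl]-3,5-bis(methoxymethoxy)-2-(trimethylsilyl)phenyl trifluoromethanesulfonate, via silyl ether 11 (not isolated), via lithium silylphenoxide 12 (not isolated)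
Conditions: HN(SiMe3)2, THF, 70 °C, then evaporation; n-BuLi (1.1 equiv), THF, −100 °C; Tf2O (1.2 equiv), −100 → −78 °C; aq NaHCO3
Reagents that add atoms: hexamethyldisilazane, C[Si](C)(C)N[Si](C)(C)C; trifluoromethanesulfonic anhydride, O=S(=O)(OS(=O)(=O)C(F)(F)F)C(F)(F)F
Why: O-silylation, bromine–lithium exchange, anionic 1,3 O→C silyl shift (retro-Brook rearrangement) and O-triflation of the resulting lithium phenoxide is the standard one-flask entry to ortho-silylaryl triflates, and the exchange should outpace ortho-lithiation next to the MOM groups at this temperature.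

Step 9
Reactants: 14 4-iodophenol
Product: 15 1-iodo-4-(methoxymethoxy)benzene
Conditions: MOMCl (1.3 equiv), i-Pr2NEt (1.6 equiv), CH2Cl2, 0 °C → rt
Reagents that add atoms: chloromethyl methyl ether, COCCl
Why: Routine phenol MOM protection (O-alkylation) gives the aryl iodide for the alkyne coupling.

Step 10
Reactants: 15 1-iodo-4-(methoxymethoxy)benzene; 16 prop-2-ynoic acid (propiolic acid)
Product: 17 3-[4-(methoxymethoxy)phenyl]prop-2-ynoic acid
Conditions: Pd(PPh3)4 (3 mol%), DBU (2.4 equiv), DMSO, 35 °C; cold aqueous citric acid work-up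
Reagents that add atoms: none
Why: Copper-free Sonogashira coupling of an aryl iodide with the amidinium propiolate near room temperature should give the arylpropiolic acid, the absence of copper and heat holding back decarboxylation.

Step 11
Reactants: 13 4-[5-(1,3-dioxolan-2-yl)-2-(methoxymethoxy)phenyl]-3,5-bis(methoxymethoxy)-2-(trimethylsilyl)phenyl trifluoromethanesulfonate; 17 3-[4-(methoxymethoxy)phenyl]prop-2-ynoic acid
Product: 20 6-[5-(1,3-dioxolan-2-yl)-2-(methoxymethoxy)phenyl]-5,7-bis(methoxymethoxy)-2-[4-(methoxymethoxy)phenyl]chromen-4-one, via aryne 18 (not isolated), via hydroxyaryl ynone 19 (not isolated)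
Conditions: 17 (1.5 equiv), CsF (4 equiv), THF, 125 °C, sealed tube
Reagents that add atoms: none
Why: Fluoride removes the silyl group with loss of triflate to give aryne 18, whose triple bond spans the future C4a and C8a, and the cesium carboxylate of 17 adds through oxygen to the aryne carbon remote from the flanking methoxymethoxy group. The aryl anion so formed next to that group attacks the ester carbonyl, and the strained four-membered alkoxide opens to the ortho-acylphenoxide 19, the net result being insertion of the aryne into the carboxyl C–O bond (O1–C8a and C4–C4a). The phenoxide then closes the pyranone by 6-endo-dig oxa-Michael addition to the ynone (O1–C2), and protonation gives flavone 20. The closest known reaction type is the fluoride-triggered insertion of arynes into the C–O bond of carboxylic acids to give ortho-hydroxyaryl ketones, which with arylpropiolic acids runs on to flavones. No stereocentre is formed. The step needs regioselective addition to the unsymmetrical aryne, secured by the inductive effect of the alkoxy group on C5 (the distorted aryne takes the nucleophile at the distal carbon), and 6-endo rather than 5-exo closure, favoured for the conjugated aryl ynone; because phenol 9 is symmetric about the biaryl axis, the aryl group can only arrive at C6.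

Step 12
Reactants: 20 6-[5-(1,3-dioxolan-2-yl)-2-(methoxymethoxy)phenyl]-5,7-bis(methoxymethoxy)-2-[4-(methoxymethoxy)phenyl]chromen-4-one
Product: 21 3-[5,7-bis(methoxymethoxy)-2-[4-(methoxymethoxy)phenyl]-4-oxochromen-6-yl]-4-(methoxymethoxy)benzaldehyde
Conditions: pyridinium p-toluenesulfonate (0.3 equiv), acetone/H2O (10:1), 45 °C, stopped at full conversion of 20
Reagents that add atoms: water, O
Why: Acid-catalysed acetal hydrolysis through an aryl-stabilised oxocarbenium ion (para-alkoxy assisted) should be far faster than ionisation of the aryl MOM ethers under this weak acid, so only the dioxolane is expected to open.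

Step 13
Reactants: 22 1-(2,4-dihydroxy-6-methoxyphenyl)ethanone
Product: 23 1-[2-hydroxy-6-methoxy-4-(methoxymethoxy)phenyl]ethanone
Conditions: MOMCl (1.05 equiv), K2CO3 (1.5 equiv), acetone, 0 °C → rt
Reagents that add atoms: chloromethyl methyl ether, COCCl
Why: The 4-hydroxyl is the more acidic and is not held in the hydrogen bond to the ketone, so mono-O-alkylation should take place there and leave the chelated 2-hydroxyl free.

Step 14
Reactants: 23 1-[2-hydroxy-6-methoxy-4-(methoxymethoxy)phenyl]ethanone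
Product: 24 tert-butyl 3-[2-hydroxy-6-methoxy-4-(methoxymethoxy)phenyl]-3-oxopropanoate
Conditions: LiN(SiMe3)2 (3.1 equiv), THF, −78 °C; Boc2O (1.1 equiv), −78 → −20 °C; aq NH4Cl
Reagents that add atoms: di-tert-butyl dicarbonate, CC(C)(C)OC(=O)OC(=O)OC(C)(C)C
Why: Claisen-type C-acylation of the phenoxide–enolate dianion at its unhindered methylene carbon should give the β-keto ester, the third equivalent of base absorbing its acidic proton and the bulky ester resisting lactonisation to a 4-hydroxycoumarin.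

Step 15
Reactants: 21 3-[5,7-bis(methoxymethoxy)-2-[4-(methoxymethoxy)phenyl]-4-oxochromen-6-yl]-4-(methoxymethoxy)benzaldehyde; 24 tert-butyl 3-[2-hydroxy-6-methoxy-4-(methoxymethoxy)phenyl]-3-oxopropanoate
Product: 25 tert-butyl 3-[3-[5,7-bis(methoxymethoxy)-2-[4-(methoxymethoxy)phenyl]-4-oxochromen-6-yl]-4-(methoxymethoxy)phenyl]-2-[2-hydroxy-6-methoxy-4-(methoxymethoxy)benzoyl]prop-2-enoate (alkene geometry not defined)
Conditions: piperidine (0.2 equiv), AcOH (0.2 equiv), 4 Å molecular sieves, toluene, rt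
Reagents that add atoms: none
Why: Knoevenagel condensation of the β-keto ester with the aryl aldehyde under piperidinium acetate with water removal should give the alkylidene, and the low temperature is meant to hold back amine-promoted ring closure.

Step 16
Reactants: 25 tert-butyl 3-[3-[5,7-bis(methoxymethoxy)-2-[4-(methoxymethoxy)phenyl]-4-oxochromen-6-yl]-4-(methoxymethoxy)phenyl]-2-[2-hydroxy-6-methoxy-4-(methoxymethoxy)benzoyl]prop-2-enoate
Product: 26 tert-butyl (2S)-2-[3-[5,7-bis(methoxymethoxy)-2-[4-(methoxymethoxy)phenyl]-4-oxochromen-6-yl]-4-(methoxymethoxy)phenyl]-5-methoxy-7-(methoxymethoxy)-4-oxochromane-3-carboxylate (C3 epimers and enol form)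
Conditions: 1-[3,5-bis(trifluoromethyl)phenyl]-3-(9-deoxy-epi-quinidin-9-yl)thiourea (10 mol%), toluene, −25 °C
Reagents that add atoms: none
Why: In this known thiourea-catalysed oxa-Michael closure of β-keto ester alkylidenes, the thiourea binds the dicarbonyl unit while the quinuclidine nitrogen activates the phenol, so 6-endo-trig addition should occur on one face of the alkylidene and set C2 as S under catalyst control, C3 staying labile and of no consequence.

Step 17
Reactants: 26 tert-butyl (2S)-2-[3-[5,7-bis(methoxymethoxy)-2-[4-(methoxymethoxy)phenyl]-4-oxochromen-6-yl]-4-(methoxymethoxy)phenyl]-5-methoxy-7-(methoxymethoxy)-4-oxochromane-3-carboxylate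
Product: 29 (2S)-2-[3-[5,7-dihydroxy-2-(4-hydroxyphenyl)-4-oxochromen-6-yl]-4-hydroxyphenyl]-7-hydroxy-5-methoxy-2,3-dihydrochromen-4-one, via pentaphenol ester 27 (not isolated), via keto acid 28 (not isolated)
Conditions: HCl (3 M) in MeOH/THF (2:1), 0 °C → rt, then 45 °C
Reagents that add atoms: none
Why: Acid-catalysed acetal exchange with methanol should remove the five MOM groups in the cold, and gentle warming then cleaves the tert-butyl ester by acidolysis and decarboxylates the β-keto acid, conditions under which the chromanone ring is not expected to open, so C2 keeps its configuration.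

**Compound list**

1 | 2-bromobenzene-1,3-diol (2-bromoresorcinol) | Oc1cccc(O)c1Br | starting material
2 | 2-bromo-1,3-bis(methoxymethoxy)benzene | COCOc1cccc(OCOC)c1Br | intermediate
3 | 3-bromo-4-hydroxybenzaldehyde | O=Cc1ccc(O)c(Br)c1 | starting material
4 | 3-bromo-4-(methoxymethoxy)benzaldehyde | COCOc1ccc(C=O)cc1Br | intermediate
5 | 2-[3-bromo-4-(methoxymethoxy)phenyl]-1,3-dioxolane | COCOc1ccc(C2OCCO2)cc1Br | intermediate
6 | 2-[5-(1,3-dioxolan-2-yl)-2-(methoxymethoxy)phenyl]-4,4,5,5-tetramethyl-1,3,2-dioxaborolane | COCOc1ccc(C2OCCO2)cc1B1OC(C)(C)C(C)(C)O1 | intermediate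
7 | 2-[3-[2,6-bis(methoxymethoxy)phenyl]-4-(methoxymethoxy)phenyl]-1,3-dioxolane | COCOc1ccc(C2OCCO2)cc1-c1c(OCOC)cccc1OCOC | intermediate
8 | 2-[4-[5-(1,3-dioxolan-2-yl)-2-(methoxymethoxy)phenyl]-3,5-bis(methoxymethoxy)phenyl]-4,4,5,5-tetramethyl-1,3,2-dioxaborolane | COCOc1ccc(C2OCCO2)cc1-c1c(OCOC)cc(B2OC(C)(C)C(C)(C)O2)cc1OCOC | intermediate
9 | 4-[5-(1,3-dioxolan-2-yl)-2-(methoxymethoxy)phenyl]-3,5-bis(methoxymethoxy)phenol | COCOc1ccc(C2OCCO2)cc1-c1c(OCOC)cc(O)cc1OCOC | intermediate
10 | 2-bromo-4-[5-(1,3-dioxolan-2-yl)-2-(methoxymethoxy)phenyl]-3,5-bis(methoxymethoxy)phenol | COCOc1ccc(C2OCCO2)cc1-c1c(OCOC)cc(O)c(Br)c1OCOC | intermediate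
11 | [2-bromo-4-[5-(1,3-dioxolan-2-yl)-2-(methoxymethoxy)phenyl]-3,5-bis(methoxymethoxy)phenoxy]trimethylsilane | COCOc1ccc(C2OCCO2)cc1-c1c(OCOC)cc(O[Si](C)(C)C)c(Br)c1OCOC | intermediate
12 | lithium 4-[5-(1,3-dioxolan-2-yl)-2-(methoxymethoxy)phenyl]-3,5-bis(methoxymethoxy)-2-(trimethylsilyl)phenolate | [Li+].COCOc1ccc(C2OCCO2)cc1-c1c(OCOC)cc([O-])c([Si](C)(C)C)c1OCOC | intermediate
13 | 4-[5-(1,3-dioxolan-2-yl)-2-(methoxymethoxy)phenyl]-3,5-bis(methoxymethoxy)-2-(trimethylsilyl)phenyl trifluoromethanesulfonate | COCOc1ccc(C2OCCO2)cc1-c1c(OCOC)cc(OS(=O)(=O)C(F)(F)F)c([Si](C)(C)C)c1OCOC | intermediate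
14 | 4-iodophenol | Oc1ccc(I)cc1 | starting material
15 | 1-iodo-4-(methoxymethoxy)benzene | COCOc1ccc(I)cc1 | intermediate
16 | prop-2-ynoic acid (propiolic acid) | C#CC(=O)O | starting material
17 | 3-[4-(methoxymethoxy)phenyl]prop-2-ynoic acid | COCOc1ccc(C#CC(=O)O)cc1 | intermediate
18 | 4-[5-(1,3-dioxolan-2-yl)-2-(methoxymethoxy)phenyl]-3,5-bis(methoxymethoxy)-1,2-didehydrobenzene (aryne) | COCOc1ccc(C2OCCO2)cc1C1=C(OCOC)C#CC=C1OCOC | intermediate
19 | 1-[3-[5-(1,3-dioxolan-2-yl)-2-(methoxymethoxy)phenyl]-6-hydroxy-2,4-bis(methoxymethoxy)phenyl]-3-[4-(methoxymethoxy)phenyl]prop-2-yn-1-one (present as its cesium phenoxide) | COCOc1ccc(C#CC(=O)c2c(O)cc(OCOC)c(-c3cc(C4OCCO4)ccc3OCOC)c2OCOC)cc1 | intermediate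
20 | 6-[5-(1,3-dioxolan-2-yl)-2-(methoxymethoxy)phenyl]-5,7-bis(methoxymethoxy)-2-[4-(methoxymethoxy)phenyl]chromen-4-one | COCOc1ccc(-c2cc(=O)c3c(OCOC)c(-c4cc(C5OCCO5)ccc4OCOC)c(OCOC)cc3o2)cc1 | intermediate
21 | 3-[5,7-bis(methoxymethoxy)-2-[4-(methoxymethoxy)phenyl]-4-oxochromen-6-yl]-4-(methoxymethoxy)benzaldehyde | COCOc1ccc(-c2cc(=O)c3c(OCOC)c(-c4cc(C=O)ccc4OCOC)c(OCOC)cc3o2)cc1 | intermediate
22 | 1-(2,4-dihydroxy-6-methoxyphenyl)ethanone | CC(=O)c1c(O)cc(O)cc1OC | starting material
23 | 1-[2-hydroxy-6-methoxy-4-(methoxymethoxy)phenyl]ethanone | CC(=O)c1c(O)cc(OCOC)cc1OC | intermediate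
24 | tert-butyl 3-[2-hydroxy-6-methoxy-4-(methoxymethoxy)phenyl]-3-oxopropanoate | CC(C)(C)OC(=O)CC(=O)c1c(O)cc(OCOC)cc1OC | intermediate
25 | tert-butyl 3-[3-[5,7-bis(methoxymethoxy)-2-[4-(methoxymethoxy)phenyl]-4-oxochromen-6-yl]-4-(methoxymethoxy)phenyl]-2-[2-hydroxy-6-methoxy-4-(methoxymethoxy)benzoyl]prop-2-enoate (alkene geometry not defined) | COCOc1ccc(-c2cc(=O)c3c(OCOC)c(-c4cc(C=C(C(=O)OC(C)(C)C)C(=O)c5c(O)cc(OCOC)cc5OC)ccc4OCOC)c(OCOC)cc3o2)cc1 | intermediate
26 | tert-butyl (2S)-2-[3-[5,7-bis(methoxymethoxy)-2-[4-(methoxymethoxy)phenyl]-4-oxochromen-6-yl]-4-(methoxymethoxy)phenyl]-5-methoxy-7-(methoxymethoxy)-4-oxochromane-3-carboxylate (C3 not defined) | COc1cc(OCOC)cc2c1C(=O)C(C(=O)OC(C)(C)C)[C@@H](c1ccc(OCOC)c(-c3c(OCOC)cc4oc(-c5ccc(OCOC)cc5)cc(=O)c4c3OCOC)c1)O2 | intermediate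
27 | tert-butyl (2S)-2-[3-[5,7-dihydroxy-2-(4-hydroxyphenyl)-4-oxochromen-6-yl]-4-hydroxyphenyl]-7-hydroxy-5-methoxy-4-oxochromane-3-carboxylate (C3 not defined) | COc1cc(O)cc2c1C(=O)C(C(=O)OC(C)(C)C)[C@@H](c1ccc(O)c(-c3c(O)cc4oc(-c5ccc(O)cc5)cc(=O)c4c3O)c1)O2 | intermediate
28 | (2S)-2-[3-[5,7-dihydroxy-2-(4-hydroxyphenyl)-4-oxochromen-6-yl]-4-hydroxyphenyl]-7-hydroxy-5-methoxy-4-oxochromane-3-carboxylic acid (C3 not defined) | COc1cc(O)cc2c1C(=O)C(C(=O)O)[C@@H](c1ccc(O)c(-c3c(O)cc4oc(-c5ccc(O)cc5)cc(=O)c4c3O)c1)O2 | intermediate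
29 | (2S)-2-[3-[5,7-dihydroxy-2-(4-hydroxyphenyl)-4-oxochromen-6-yl]-4-hydroxyphenyl]-7-hydroxy-5-methoxy-2,3-dihydrochromen-4-one | COc1cc(O)cc2c1C(=O)C[C@@H](c1ccc(O)c(-c3c(O)cc4oc(-c5ccc(O)cc5)cc(=O)c4c3O)c1)O2 | target

**Step count and risks**

Total: 17 steps. Longest linear sequence: 12 steps (from 3 through steps 2, 3, 4, 5, 6, 7, 8, 11, 12, 15, 16, 17).

Steps most likely to fail:

1. Step 11. The aryl anion may be protonated by the acid before it reaches the carboxyl carbon (O-arylation in place of C–O insertion), the cesium arylpropiolate may lose CO2 at 125 °C, or the crowded aryne may be consumed unselectively. The fallback sets out from 10 and 17 and returns at 20, making the same bonds one after the other. Acid 17 is converted with MeNHOMe·HCl, EDC·HCl and Et3N in CH2Cl2 into N-methoxy-N-methyl-3-[4-(methoxymethoxy)phenyl]prop-2-ynamide F1. Bromophenol 10 with n-BuLi (2.2 equiv, THF, −78 °C) gives the lithium phenoxide carrying an ortho aryllithium, which is acylated at carbon by F1 and, after a cold NH4Cl quench, should give hydroxyaryl ynone 19. K2CO3 in acetone (or Et2NH in EtOH) then closes 19 to 20 by 6-endo-dig oxa-Michael addition.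

2. Step 16. Enantiocontrol may erode, either through ring closure of the doubly activated alkylidene without the catalyst (it may begin under the amine of step 15) or through poor facial discrimination on a substrate with a 6′-methoxy group and a very large β-aryl group. The fallback sets out from 21 and 23 and returns at 29. Claisen–Schmidt condensation (KOH, EtOH/THF, rt) gives (2E)-3-[3-[5,7-bis(methoxymethoxy)-2-[4-(methoxymethoxy)phenyl]-4-oxochromen-6-yl]-4-(methoxymethoxy)phenyl]-1-[2-hydroxy-6-methoxy-4-(methoxymethoxy)phenyl]prop-2-en-1-one F2. NaOAc in refluxing EtOH closes it to racemic 2-[3-[5,7-bis(methoxymethoxy)-2-[4-(methoxymethoxy)phenyl]-4-oxochromen-6-yl]-4-(methoxymethoxy)phenyl]-5-methoxy-7-(methoxymethoxy)-2,3-dihydrochromen-4-one F3. Preparative HPLC on a cellulose tris(3,5-dimethylphenylcarbamate) phase separates the enantiomers and provides (2S)-2-[3-[5,7-bis(methoxymethoxy)-2-[4-(methoxymethoxy)phenyl]-4-oxochromen-6-yl]-4-(methoxymethoxy)phenyl]-5-methoxy-7-(methoxymethoxy)-2,3-dihydrochromen-4-one F4; the (2R) antipode is returned to F3 by base-mediated ring opening and reclosure. HCl (2 M) in MeOH/THF at 0 °C → rt then removes the five MOM groups to give 29.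

3. Step 8. n-BuLi may deprotonate next to a MOM group instead of exchanging bromine, the aryllithium chelated by the flanking MOM oxygen may be slow to take up silicon, or Tf2O may attack acetal oxygens. The fallback sets out from 9 and returns at 13, replacing bromination and silyl migration by directed ortho-metalation. ClC(O)NEt2 and K2CO3 in MeCN at 60 °C give 4-[5-(1,3-dioxolan-2-yl)-2-(methoxymethoxy)phenyl]-3,5-bis(methoxymethoxy)phenyl N,N-diethylcarbamate F5. s-BuLi/TMEDA in THF at −78 °C lithiates the position flanked by the carbamate and a MOM ether (both ortho sites are equivalent), and Me3SiCl gives 4-[5-(1,3-dioxolan-2-yl)-2-(methoxymethoxy)phenyl]-3,5-bis(methoxymethoxy)-2-(trimethylsilyl)phenyl N,N-diethylcarbamate F6. LiAlH4 in THF at 0 °C cleaves the carbamate to 4-[5-(1,3-dioxolan-2-yl)-2-(methoxymethoxy)phenyl]-3,5-bis(methoxymethoxy)-2-(trimethylsilyl)phenol F7. Tf2O and pyridine in CH2Cl2 at −20 °C then give 13.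

**Further compounds**

F1 | step 11 | N-methoxy-N-methyl-3-[4-(methoxymethoxy)phenyl]prop-2-ynamide | CON(C)C(=O)C#Cc1ccc(OCOC)cc1
F2 | step 16 | (2E)-3-[3-[5,7-bis(methoxymethoxy)-2-[4-(methoxymethoxy)phenyl]-4-oxochromen-6-yl]-4-(methoxymethoxy)phenyl]-1-[2-hydroxy-6-methoxy-4-(methoxymethoxy)phenyl]prop-2-en-1-one | COCOc1ccc(-c2cc(=O)c3c(OCOC)c(-c4cc(/C=C/C(=O)c5c(O)cc(OCOC)cc5OC)ccc4OCOC)c(OCOC)cc3o2)cc1
F3 | step 16 | racemic 2-[3-[5,7-bis(methoxymethoxy)-2-[4-(methoxymethoxy)phenyl]-4-oxochromen-6-yl]-4-(methoxymethoxy)phenyl]-5-methoxy-7-(methoxymethoxy)-2,3-dihydrochromen-4-one | COc1cc(OCOC)cc2c1C(=O)CC(c1ccc(OCOC)c(-c3c(OCOC)cc4oc(-c5ccc(OCOC)cc5)cc(=O)c4c3OCOC)c1)O2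
F4 | step 16 | (2S)-2-[3-[5,7-bis(methoxymethoxy)-2-[4-(methoxymethoxy)phenyl]-4-oxochromen-6-yl]-4-(methoxymethoxy)phenyl]-5-methoxy-7-(methoxymethoxy)-2,3-dihydrochromen-4-one | COc1cc(OCOC)cc2c1C(=O)C[C@@H](c1ccc(OCOC)c(-c3c(OCOC)cc4oc(-c5ccc(OCOC)cc5)cc(=O)c4c3OCOC)c1)O2
F5 | step 8 | 4-[5-(1,3-dioxolan-2-yl)-2-(methoxymethoxy)phenyl]-3,5-bis(methoxymethoxy)phenyl N,N-diethylcarbamate | CCN(CC)C(=O)Oc1cc(OCOC)c(-c2cc(C3OCCO3)ccc2OCOC)c(OCOC)c1
F6 | step 8 | 4-[5-(1,3-dioxolan-2-yl)-2-(methoxymethoxy)phenyl]-3,5-bis(methoxymethoxy)-2-(trimethylsilyl)phenyl N,N-diethylcarbamate | CCN(CC)C(=O)Oc1cc(OCOC)c(-c2cc(C3OCCO3)ccc2OCOC)c(OCOC)c1[Si](C)(C)C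
F7 | step 8 | 4-[5-(1,3-dioxolan-2-yl)-2-(methoxymethoxy)phenyl]-3,5-bis(methoxymethoxy)-2-(trimethylsilyl)phenol | COCOc1cc(O)c([Si](C)(C)C)c(OCOC)c1-c1cc(C2OCCO2)ccc1OCOC
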